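The readings stem from a simulated flask with constants of no real substance; noise was put on by code.

We have no rate constants to start from, so we build a time constant out of the readings by counting turnovers.

the same everywhere: free catalyst 5 mol%; second catalyst 0.2 mol%; added ligand 110 mM
- epsilon: substrate 0.94 M; partner 2 equiv; capture agent 0.42 M; run made earlier
- alpha: substrate 1.4 M; partner 2 equiv; capture agent 0.21 M; run made earlier
- flask: substrate 1.4 M; partner 2.00 equiv; capture agent 0.420 M

- epsilon (time / min: product / %): 0.333: 4.4; 0.500: 8.4; 0.833: 14.2; 1.33: 22.7; 2.50: 39.5; 4.00: 53.6
- alpha (time / min: product / %): 0.333: 8.9; 0.667: 20.6; 1.00: 30.8; 2.00: 55.2; 4.00: 78.6

(readings scatter by 0.5 percentage points)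

- "the catalyst" is free catalyst with its forms; second catalyst is a second catalyst
- what has left substrate counts as converted, also if it is not yet product

- apparent order in free catalyst when 10% of the substrate are converted (percent change of the rate of making product for one percent more free catalyst charged)

From the alpha run, taking the product slope between 0.333 min and 1.00 min, we reckon:

τ = c(second catalyst, as charged) / rate of making product = 0.365 s

This is the turnover time of the second catalyst: the average time one second catalyst takes per product made, the inverse of the usual turnover frequency. The same reckoning on the epsilon run, between 0.500 min and 1.33 min, gives 0.697 s, twice as long.

Now the settings, one by one. By hand, more substrate should shorten τ, since partner and free catalyst are charged in proportion to it. More capture agent should lengthen τ, if it takes material away from product. But the two runs turned both settings at once, so the gap in τ cannot be shared out between them. This flask has the substrate of alpha and the capture agent of epsilon.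

The loading of free catalyst stands at the same mol% in both runs, so neither run turns it by itself. We have the count: reckoned on its charge, in the alpha run its turnover time is 9.14 s, longer than τ. On this count the second catalyst is the busier one, so we lean towards an order well below one, without a figure.

The forecast says 0.9, against our lean, picturing “a catalyst turnover with partial sequestration by capture agent and ligand”.

The flask gives 0.23.

    substrate + free catalyst ⇌ free catalyst + open intermediate (K = 0.377, k = 2.16 /M/s)
    second catalyst + open intermediate ⇌ catalyst intermediate (K = 390 /M, k = 37.1 /M/s)
    partner + catalyst intermediate → second catalyst + product (k = 1.72 /M/s)
    free catalyst + added ligand ⇌ idle complex, settled at all times (K = 110 /M)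
    open intermediate + capture agent → trapped intermediate (k = 0.0723 /M/s)

At 0.400 min free catalyst stands at 15.2% of the catalyst charged. At 10% conversion, reached at 0.0874 min, this flask makes product at 0.361 M/min, so its τ is 0.466 s. Free catalyst at 0.400 min counts 3.80 per second catalyst charged, each working at 180 /min with substrate as charged. Taken at these values, forward step alone, that is one open intermediate per second catalyst charged every 0.0869 s, shorter than the τ of 0.466 s.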